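**Retrosynthetic overview** (germacrane numbering: C12 lactone carbonyl, C13 exocyclic CH2, C6 lactone carbinol, C8 angelate carbinol, C3 acetate carbinol, C1 free carbinol, C15 CH2OH on C4)
1. Target 22 ⇐ TBS removal and Mitsunobu angeloylation (inversion at C8) of the ten-membered hydroxy lactone 19.
2. Ten-membered ring ⇐ C7–C8 bond: intramolecular CrCl2 Barbier allylation of enal 18 by its own 3-(bromomethyl)butenolide (sets C7 and C8, creates C11=C13); this ring is formed last.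
3. Butenolide (C6–O–C12) and the 4Z alkene ⇐ key step: singlet-oxygen dearomatisation of furan 7 to a cis-keto-enal, then asymmetric NiCl2/CrCl2 alkenylation–lactonisation with iodoacrylate 10 (sets C6); C3 follows by CBS reduction and acetylation.
4. Furan 7 ⇐ C2-lithiated furan-3-ylmethanol 4 + (R)-alkenyl epoxide 3 (sets C1; from enal 1 by Corey–Chaykovsky epoxidation and hydrolytic kinetic resolution).
5. Ring order: furan (purchased, later unravelled) → butenolide → ten-membered carbocycle.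

Assumption: (E)-4,4-dimethoxy-2-methylbut-2-enal (1) is taken as a purchasable C5 building block. TBS = tert-butyldimethylsilyl; TBSO = TBS ether oxygen.

**Route**

Step 1
Reactants: 1 (E)-4,4-dimethoxy-2-methylbut-2-enal
Product: 2 rac-2-[(E)-4,4-dimethoxybut-2-en-2-yl]oxirane
Conditions: Me3S+ I−, KOtBu, DMSO/THF, 0 °C to rt
Reagents that add atoms: trimethylsulfonium iodide, C[S+](C)C.[I-]
Why: Corey–Chaykovsky epoxidation, in which dimethylsulfonium methylide adds 1,2 to the enal carbonyl and closes to the alkenyl oxirane; no stereocontrol is needed because the racemate is resolved in step 2.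

Step 2
Reactants: 2 rac-2-[(E)-4,4-dimethoxybut-2-en-2-yl]oxirane
Product: 3 (R)-2-[(E)-4,4-dimethoxybut-2-en-2-yl]oxirane
Conditions: (salen)Co(OAc) (0.5 mol%, the antipode that hydrolyses the (S)-epoxide), H2O (0.55 equiv), THF, 0 °C to rt
Reagents that add atoms: none
Why: Jacobsen hydrolytic kinetic resolution, in which (salen)Co(OAc) hydrolyses the (S)-epoxide selectively so that the (R)-epoxide carrying the future C1 stereocentre is recovered in high ee.

Step 3
Reactants: 3 (R)-2-[(E)-4,4-dimethoxybut-2-en-2-yl]oxirane; 4 furan-3-ylmethanol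
Product: 6 (2S,3E)-1-[3-(hydroxymethyl)furan-2-yl]-5,5-dimethoxy-3-methylpent-3-en-2-ol, via dilithiated furan 5 (not isolated)
Conditions: n-BuLi (2.2 equiv), THF, −78 to 0 °C; then 3, DMPU, −20 °C to rt; H2O
Reagents that add atoms: none
Why: Alkoxide-directed C2 lithiation of 4 followed by SN2 epoxide opening at the unhindered terminal CH2 (no Lewis acid, so allylic and SN2' opening are suppressed), which leaves the C1 configuration untouched.

Step 4
Reactants: 6 (2S,3E)-1-[3-(hydroxymethyl)furan-2-yl]-5,5-dimethoxy-3-methylpent-3-en-2-ol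
Product: 7 3-(TBSO-methyl)-2-[(2S,3E)-2-(TBSO)-5,5-dimethoxy-3-methylpent-3-en-1-yl]furan
Conditions: TBSCl (2.5 equiv), imidazole, DMF, rt
Reagents that add atoms: tert-butyldimethylsilyl chloride, CC(C)(C)[Si](C)(C)Cl
Why: Standard silyl ether formation under basic conditions protects the C15 and C1 hydroxyls while the dimethyl acetal survives.

Step 5
Reactants: 8 methyl propiolate; 9 formaldehyde (from cracked paraformaldehyde)
Product: 10 methyl (Z)-2-(hydroxymethyl)-3-iodoacrylate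
Conditions: MgI2, CH2Cl2, 0 °C to rt; aqueous work-up
Reagents that add atoms: magnesium iodide, [Mg+2].[I-].[I-]
Why: Halo-aldol (β-iodo Morita–Baylis–Hillman) reaction, in which iodide adds conjugately to the propiolate and the allenolate (O–MgI) is trapped by formaldehyde to give the Z-iodoacrylate with iodine cis to the ester.

Step 6
Reactants: 7 3-(TBSO-methyl)-2-[(2S,3E)-2-(TBSO)-5,5-dimethoxy-3-methylpent-3-en-1-yl]furan; 10 methyl (Z)-2-(hydroxymethyl)-3-iodoacrylate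
Product: 14 (5R)-5-[(1Z,5S,6E)-5-(TBSO)-2-(TBSO-methyl)-8,8-dimethoxy-6-methyl-3-oxoocta-1,6-dien-1-yl]-3-(hydroxymethyl)furan-2(5H)-one, via furan endoperoxide 11 (not isolated), via cis-keto-enal 12 (not isolated), via hydroxy ester 13 (not isolated)
Conditions: O2, hν, tetraphenylporphyrin (cat.), CH2Cl2, −78 °C; Me2S, −78 °C to rt; evaporate; then 10, CrCl2 (15 mol%), N-[2-(4-isopropyl-4,5-dihydrooxazol-2-yl)-6-methylphenyl]methanesulfonamide (17 mol%, antipode giving 6R), proton sponge (17 mol%), NiCl2·dmp (2 mol%, dmp = 2,9-dimethyl-1,10-phenanthroline), Mn, Cp2ZrCl2, LiCl, MeCN, rt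
Reagents that add atoms: dioxygen, O=O
Why: Furan photooxygenation ([4+2] addition of singlet oxygen) and Me2S reduction unravel the aromatic ring to the cis-keto-enal, fixing the 4Z alkene and differentiating the C3 ketone from the C6 aldehyde; the crude aldehyde then undergoes a catalytic asymmetric Nozaki–Hiyama–Kishi alkenylation in which the CrCl2/sulfonamide catalyst sets C6 (R), and the cis ester lactonises at once to the butenolide, which also blocks re-aromatisation.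

Step 7
Reactants: 14 (5R)-5-[(1Z,5S,6E)-5-(TBSO)-2-(TBSO-methyl)-8,8-dimethoxy-6-methyl-3-oxoocta-1,6-dien-1-yl]-3-(hydroxymethyl)furan-2(5H)-one
Product: 15 (5R)-3-(bromomethyl)-5-[(1Z,5S,6E)-5-(TBSO)-2-(TBSO-methyl)-8,8-dimethoxy-6-methyl-3-oxoocta-1,6-dien-1-yl]furan-2(5H)-one
Conditions: CBr4, PPh3, CH2Cl2, 0 °C
Reagents that add atoms: carbon tetrabromide, BrC(Br)(Br)Br
Why: Appel bromination of the primary allylic alcohol under neutral conditions, which tolerates the acetal, the silyl ethers and the base-sensitive C6–H of the butenolide.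

Step 8
Reactants: 15 (5R)-3-(bromomethyl)-5-[(1Z,5S,6E)-5-(TBSO)-2-(TBSO-methyl)-8,8-dimethoxy-6-methyl-3-oxoocta-1,6-dien-1-yl]furan-2(5H)-one
Product: 16 (5R)-3-(bromomethyl)-5-[(1Z,3S,5S,6E)-5-(TBSO)-2-(TBSO-methyl)-3-hydroxy-8,8-dimethoxy-6-methylocta-1,6-dien-1-yl]furan-2(5H)-one
Conditions: (R)-2-methyl-CBS-oxazaborolidine (0.5 equiv), catecholborane, toluene, −78 °C; H2O work-up
Reagents that add atoms: none
Why: Corey–Bakshi–Shibata reduction, in which the (R)-oxazaborolidine delivers hydride to the acyclic enone with the alkenyl group as the large substituent and so sets C3 (S) under reagent control; removing the ketone here also prevents a five-ring attack of C7 on C3 in step 11.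

Step 9
Reactants: 16 (5R)-3-(bromomethyl)-5-[(1Z,3S,5S,6E)-5-(TBSO)-2-(TBSO-methyl)-3-hydroxy-8,8-dimethoxy-6-methylocta-1,6-dien-1-yl]furan-2(5H)-one
Product: 17 (5R)-5-[(1Z,3S,5S,6E)-3-acetoxy-5-(TBSO)-2-(TBSO-methyl)-8,8-dimethoxy-6-methylocta-1,6-dien-1-yl]-3-(bromomethyl)furan-2(5H)-one
Conditions: AcCl, 2,4,6-collidine, CH2Cl2, −20 to 0 °C
Reagents that add atoms: acetyl chloride, CC(=O)Cl
Why: O-acetylation with acetyl chloride and the hindered base collidine installs the C3 acetate without quaternising the allylic bromide or epimerising C6.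

Step 10
Reactants: 17 (5R)-5-[(1Z,3S,5S,6E)-3-acetoxy-5-(TBSO)-2-(TBSO-methyl)-8,8-dimethoxy-6-methylocta-1,6-dien-1-yl]-3-(bromomethyl)furan-2(5H)-one
Product: 18 (2E,4S,6S,7Z)-6-acetoxy-8-[(2R)-4-(bromomethyl)-5-oxo-2,5-dihydrofuran-2-yl]-4-(TBSO)-7-(TBSO-methyl)-3-methylocta-2,7-dienal
Conditions: 10% aq. oxalic acid, SiO2, CH2Cl2, rt
Reagents that add atoms: water, O
Why: Mild acid hydrolysis of the allylic dimethyl acetal unmasks the E-enal (C8) while the silyl ethers, acetate and bromide survive.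

Step 11
Reactants: 18 (2E,4S,6S,7Z)-6-acetoxy-8-[(2R)-4-(bromomethyl)-5-oxo-2,5-dihydrofuran-2-yl]-4-(TBSO)-7-(TBSO-methyl)-3-methylocta-2,7-dienal
Product: 19 (1S,3S,6R,7R,8S)-3-acetoxy-1,15-bis(TBSO)-8-hydroxygermacra-4Z,9E,11(13)-trien-6,12-olide
Conditions: CrCl2 (8 equiv), THF, 2 mM (syringe pump), rt; aqueous work-up
Reagents that add atoms: none
Why: Intramolecular Nozaki–Hiyama (chromium Barbier) allylation, in which the allyl–CrCl2 species attacks the aldehyde through its γ-carbon C7 in a chair transition state, anti to the C6 substituent (trans-fused lactone, 7R) and with the aldehyde chain equatorial (anti adduct, 8S), closing the ten-membered ring and creating the exocyclic methylene.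

Step 12
Reactants: 19 (1S,3S,6R,7R,8S)-3-acetoxy-1,15-bis(TBSO)-8-hydroxygermacra-4Z,9E,11(13)-trien-6,12-olide; 20 angelic acid, (Z)-2-methylbut-2-enoic acid
Product: 21 (1S,3S,6R,7R,8R)-3-acetoxy-8-angeloyloxy-1,15-bis(TBSO)germacra-4Z,9E,11(13)-trien-6,12-olide
Conditions: PPh3, DIAD, toluene, 0 °C to rt
Reagents that add atoms: none
Why: Mitsunobu esterification inverts C8 (S to R) by SN2 displacement of the alkoxyphosphonium ion by angelate, installing the ester with the required configuration without the base or heat that isomerise angelates to tiglates.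

Step 13
Reactants: 21 (1S,3S,6R,7R,8R)-3-acetoxy-8-angeloyloxy-1,15-bis(TBSO)germacra-4Z,9E,11(13)-trien-6,12-olide
Product: 22 (1S,3S,6R,7R,8R)-3-acetoxy-8-angeloyloxy-1,15-dihydroxygermacra-4Z,9E,11(13)-trien-6,12-olide (CNP0153210.6)
Conditions: HF·pyridine, THF/pyridine, 0 °C to rt
Reagents that add atoms: none
Why: Fluoride-mediated desilylation removes both TBS ethers under buffered conditions that leave the acetate, the angelate and the α-methylene lactone intact.

**Compound list**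
1 | (E)-4,4-dimethoxy-2-methylbut-2-enal | O=C/C(C)=C/C(OC)OC | starting material
2 | rac-2-[(E)-4,4-dimethoxybut-2-en-2-yl]oxirane | C1OC1/C(C)=C/C(OC)OC | intermediate
3 | (R)-2-[(E)-4,4-dimethoxybut-2-en-2-yl]oxirane | C1O[C@@H]1/C(C)=C/C(OC)OC | intermediate
4 | furan-3-ylmethanol | OCc1ccoc1 | starting material
5 | 2-lithio-3-(lithiooxymethyl)furan | [Li]OCc1ccoc1[Li] | intermediate
6 | (2S,3E)-1-[3-(hydroxymethyl)furan-2-yl]-5,5-dimethoxy-3-methylpent-3-en-2-ol | OCc1ccoc1C[C@H](O)/C(C)=C/C(OC)OC | intermediate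
7 | 3-(TBSO-methyl)-2-[(2S,3E)-2-(TBSO)-5,5-dimethoxy-3-methylpent-3-en-1-yl]furan | CC(C)(C)[Si](C)(C)OCc1ccoc1C[C@H](O[Si](C)(C)C(C)(C)C)/C(C)=C/C(OC)OC | intermediate
8 | methyl propiolate | C#CC(=O)OC | starting material
9 | formaldehyde (from paraformaldehyde) | C=O | starting material
10 | methyl (Z)-2-(hydroxymethyl)-3-iodoacrylate | COC(=O)/C(CO)=C\I | intermediate
11 | 1-[(2S,3E)-2-(TBSO)-5,5-dimethoxy-3-methylpent-3-en-1-yl]-6-(TBSO-methyl)-2,3,7-trioxabicyclo[2.2.1]hept-5-ene (both bridgehead epimers) | CC(C)(C)[Si](C)(C)OCC1=CC2OOC1(O2)C[C@H](O[Si](C)(C)C(C)(C)C)/C(C)=C/C(OC)OC | intermediate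
12 | (2Z,6S,7E)-6-(TBSO)-3-(TBSO-methyl)-9,9-dimethoxy-7-methyl-4-oxonona-2,7-dienal | O=C/C=C(/CO[Si](C)(C)C(C)(C)C)C(=O)C[C@H](O[Si](C)(C)C(C)(C)C)/C(C)=C/C(OC)OC | intermediate
13 | methyl (2Z,4R,5Z,9S,10E)-9-(TBSO)-6-(TBSO-methyl)-4-hydroxy-2-(hydroxymethyl)-12,12-dimethoxy-10-methyl-7-oxododeca-2,5,10-trienoate | COC(=O)/C(CO)=C\[C@H](O)/C=C(/CO[Si](C)(C)C(C)(C)C)C(=O)C[C@H](O[Si](C)(C)C(C)(C)C)/C(C)=C/C(OC)OC | intermediate
14 | (5R)-5-[(1Z,5S,6E)-5-(TBSO)-2-(TBSO-methyl)-8,8-dimethoxy-6-methyl-3-oxoocta-1,6-dien-1-yl]-3-(hydroxymethyl)furan-2(5H)-one | O=C1O[C@H](/C=C(/CO[Si](C)(C)C(C)(C)C)C(=O)C[C@H](O[Si](C)(C)C(C)(C)C)/C(C)=C/C(OC)OC)C=C1CO | intermediate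
15 | (5R)-3-(bromomethyl)-5-[(1Z,5S,6E)-5-(TBSO)-2-(TBSO-methyl)-8,8-dimethoxy-6-methyl-3-oxoocta-1,6-dien-1-yl]furan-2(5H)-one | O=C1O[C@H](/C=C(/CO[Si](C)(C)C(C)(C)C)C(=O)C[C@H](O[Si](C)(C)C(C)(C)C)/C(C)=C/C(OC)OC)C=C1CBr | intermediate
16 | (5R)-3-(bromomethyl)-5-[(1Z,3S,5S,6E)-5-(TBSO)-2-(TBSO-methyl)-3-hydroxy-8,8-dimethoxy-6-methylocta-1,6-dien-1-yl]furan-2(5H)-one | O=C1O[C@H](/C=C(/CO[Si](C)(C)C(C)(C)C)[C@@H](O)C[C@H](O[Si](C)(C)C(C)(C)C)/C(C)=C/C(OC)OC)C=C1CBr | intermediate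
17 | (5R)-5-[(1Z,3S,5S,6E)-3-acetoxy-5-(TBSO)-2-(TBSO-methyl)-8,8-dimethoxy-6-methylocta-1,6-dien-1-yl]-3-(bromomethyl)furan-2(5H)-one | O=C1O[C@H](/C=C(/CO[Si](C)(C)C(C)(C)C)[C@@H](OC(C)=O)C[C@H](O[Si](C)(C)C(C)(C)C)/C(C)=C/C(OC)OC)C=C1CBr | intermediate
18 | (2E,4S,6S,7Z)-6-acetoxy-8-[(2R)-4-(bromomethyl)-5-oxo-2,5-dihydrofuran-2-yl]-4-(TBSO)-7-(TBSO-methyl)-3-methylocta-2,7-dienal | O=C1O[C@H](/C=C(/CO[Si](C)(C)C(C)(C)C)[C@@H](OC(C)=O)C[C@H](O[Si](C)(C)C(C)(C)C)/C(C)=C/C=O)C=C1CBr | intermediate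
19 | (1S,3S,6R,7R,8S)-3-acetoxy-1,15-bis(TBSO)-8-hydroxygermacra-4Z,9E,11(13)-trien-6,12-olide | C=C1C(=O)O[C@@H]2/C=C(/CO[Si](C)(C)C(C)(C)C)[C@@H](OC(C)=O)C[C@H](O[Si](C)(C)C(C)(C)C)/C(C)=C/[C@H](O)[C@@H]12 | intermediate
20 | angelic acid, (Z)-2-methylbut-2-enoic acid | C/C=C(/C)C(=O)O | starting material
21 | (1S,3S,6R,7R,8R)-3-acetoxy-8-angeloyloxy-1,15-bis(TBSO)germacra-4Z,9E,11(13)-trien-6,12-olide | C=C1C(=O)O[C@@H]2/C=C(/CO[Si](C)(C)C(C)(C)C)[C@@H](OC(C)=O)C[C@H](O[Si](C)(C)C(C)(C)C)/C(C)=C/[C@@H](OC(=O)/C(C)=C\C)[C@@H]12 | intermediate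
22 | (1S,3S,6R,7R,8R)-3-acetoxy-8-angeloyloxy-1,15-dihydroxygermacra-4Z,9E,11(13)-trien-6,12-olide (CNP0153210.6) | C=C1C(=O)O[C@@H]2/C=C(/CO)[C@@H](OC(C)=O)C[C@H](O)/C(C)=C/[C@@H](OC(=O)/C(C)=C\C)[C@@H]12 | target

**Step count and risks**
Total step count: 13 (12 on the main line plus step 5 for reagent 10).
Longest linear sequence: 12 steps (1 to 22 through steps 1–4 and 6–13).

Three steps most likely to fail:

Step 6 (dearomatisation and asymmetric alkenylation–lactonisation). The cis-keto-enal 12 can isomerise, can be reduced by low-valent chromium, or can revert to a furan after addition; the enantioselectivity on this enal is also untested. The fallback sets out from crude keto-enal 12 and comes back at bromide 15. Enantioselective vinyl transfer from divinylzinc ((−)-MIB or its antipode, toluene, −20 °C) gives the zinc alkoxide of the vinyl carbinol F1. This is acylated in the same flask with 2-(bromomethyl)acryloyl chloride to the 2-(bromomethyl)acrylate F2. Ring-closing metathesis (second-generation Hoveyda–Grubbs catalyst, toluene, 60 °C) then closes the butenolide to 15 directly, so no chromium meets the ene-dicarbonyl and step 7 is skipped.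

Step 11 (ten-membered ring closure). The ring may not close, may close cis-fused, or may give the other C8 epimer. The fallback sets out from aldehyde 18 and comes back at angelate 21. Stannylation (Bu3SnSnBu3, Pd(PPh3)4, THF) converts the bromide into the allylstannane F3. BF3·OEt2 (CH2Cl2, −78 °C, high dilution) then closes the ring through an open transition state, which is expected to give the syn adduct, the 8R alcohol F4. Yamaguchi esterification of F4 with 20 (2,4,6-trichlorobenzoyl chloride, Et3N, DMAP, toluene; retention) gives 21, and step 12 is not needed.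

Step 12 (Mitsunobu angeloylation). The hindered allylic alcohol may react by SN2', eliminate, or give tiglate. The fallback sets out from 19 and comes back at 21. Mesylation (MsCl, Et3N, CH2Cl2, −20 °C) gives the C8 mesylate F5, which is displaced with inversion by cesium (Z)-2-methylbut-2-enoate (from 20 and Cs2CO3, 18-crown-6, toluene, 60 °C).

Further compounds
F1 | step 6 | (3S,4Z,8S,9E)-8-(TBSO)-5-(TBSO-methyl)-3-hydroxy-11,11-dimethoxy-9-methylundeca-1,4,9-trien-6-one | C=C[C@H](O)/C=C(/CO[Si](C)(C)C(C)(C)C)C(=O)C[C@H](O[Si](C)(C)C(C)(C)C)/C(C)=C/C(OC)OC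
F2 | step 6 | 2-(bromomethyl)acrylate ester of F1 at the C3 hydroxyl | C=C[C@H](OC(=O)C(=C)CBr)/C=C(/CO[Si](C)(C)C(C)(C)C)C(=O)C[C@H](O[Si](C)(C)C(C)(C)C)/C(C)=C/C(OC)OC
F3 | step 11 | (2E,4S,6S,7Z)-6-acetoxy-4-(TBSO)-7-(TBSO-methyl)-3-methyl-8-[(2R)-5-oxo-4-(tributylstannylmethyl)-2,5-dihydrofuran-2-yl]octa-2,7-dienal | O=C1O[C@H](/C=C(/CO[Si](C)(C)C(C)(C)C)[C@@H](OC(C)=O)C[C@H](O[Si](C)(C)C(C)(C)C)/C(C)=C/C=O)C=C1C[Sn](CCCC)(CCCC)CCCC
F4 | step 11 | (1S,3S,6R,7R,8R)-3-acetoxy-1,15-bis(TBSO)-8-hydroxygermacra-4Z,9E,11(13)-trien-6,12-olide | C=C1C(=O)O[C@@H]2/C=C(/CO[Si](C)(C)C(C)(C)C)[C@@H](OC(C)=O)C[C@H](O[Si](C)(C)C(C)(C)C)/C(C)=C/[C@@H](O)[C@@H]12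
F5 | step 12 | (1S,3S,6R,7S,8S)-3-acetoxy-1,15-bis(TBSO)-8-(methanesulfonyloxy)germacra-4Z,9E,11(13)-trien-6,12-olide | C=C1C(=O)O[C@@H]2/C=C(/CO[Si](C)(C)C(C)(C)C)[C@@H](OC(C)=O)C[C@H](O[Si](C)(C)C(C)(C)C)/C(C)=C/[C@H](OS(C)(=O)=O)[C@@H]12
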